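## Analysis of the target

Locants C1–C15 are germacrane locants and are used for every intermediate: ring carbons C1–C10, C11–C13 the methylene-lactone carbons, C14 the ester carbon on C10, C15 the methyl on C4.

- The target is a germacranolide. Its ten-membered carbocycle is fused through C6–C7 to an α-methylene-γ-butyrolactone (O6–C12(=O)–C11(=C13)–C7) and through C4–C5 to an oxirane. C10 carries the methyl ester, O8 the angelate and O9 is free.
- Six stereocentres (4R,5S,6R,7R,8S,9S) lie on the unbroken run C4–C9. The oxirane is cis (C3 and C6 on one side), the lactone is cis-fused (H6 and H7 on one face), C11 and O8 are cis on the ring, and O8/O9 are trans on the ring, which is threo along the chain.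
- The C1=C10 enoate has C2 and C9 cis, so the double bond is cis within the ring although its descriptor is E.
- Sensitive groups: the α-methylene lactone (Michael acceptor and dipolarophile), the angelate (drifts to the tiglate with nucleophiles or base), the O8 ester beside a free O9 hydroxyl (acyl shift), the oxirane and the allylic C6–O bond (acid).
- The difficulty is a medium ring that must be made with three geometric elements (two ring-cis alkene-derived units and the cis lactone) and five stereocentres that flank each other on a flexible ring.
- The strategy rests on two observations. C6, C5, C4 (with C15), C3, C2 and C1 are the six ring atoms of 3-methylcyclohex-2-enone, with the Z alkene that becomes the cis oxirane already locked inside that ring. The threo C8–C9 diol sits on the bond that a [3,3] shift of a 1,2-dialkenyl derivative of that ring would create.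

## Retrosynthetic reasoning

**Oxirane (37 ⇒ 36).** The C4–O and C5–O bonds are removed last in the backward sense, because the oxirane is the most acid-labile group and the C4=C5 alkene of 36 is the only alkene not conjugated to a carbonyl. The forward step needs site selectivity (secured electronically) and face selectivity (peripheral attack on the ring-cis alkene).

**Ester and O9 adjustment (36 ⇒ 35 ⇒ 34).** The methyl ester is traced to the acid 35 and further to the tert-butyl ester and MOM ether of 34. The tert-butyl group is needed much earlier, where a tertiary alkoxide sits three carbons from C14. Both groups fall in one acid step, placed before the oxirane exists, and the acid is re-esterified without diazomethane, which would add to the methylene lactone.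

**Angelate (34 ⇒ 31 + 32).** The O8–acyl bond is cut to give alcohol 31 and angelic acid 32. Acylation is placed after the lactone methylenation, because the enolate chemistry of that step would deconjugate or migrate an angelate.

**PMB and methylene (31 ⇒ 30 ⇒ 26).** The PMB ether of 30 is the latent O8 hydroxyl. The C11=C13 bond is cut to leave the plain cis-lactone 26. Mannich methylenation of the lactone enolate is done while O8 and O9 are still ethers, so no alkoxide or enolisable ester competes.

**Lactone (26 ⇒ 24).** The O6–C12 bond and the C6–H bond are disconnected to the keto diester 24. 1,2-Reduction of the enone from the face away from the C7 arm gives the cis hydroxy ester, which closes by itself, and the methyl ester reacts while the tert-butyl ester does not.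

**C7–C11 (24 ⇒ 21 + 22).** The acetate arm is cut off at C7, leading to cyclodecadienone 21 and methyl bromoacetate 22. C7 is the α′ carbon of the enone, so it is the kinetic enolate position, and the neighbouring C8 ether can steer the electrophile.

**Ring expansion (21 ⇒ 18).** This is the central disconnection. The C8–C9 bond is cut and the C1–C6 bond is re-formed, which folds the ten-membered ring back to cyclohexenol 18. The reason for cutting here and not at a ring bond that would need an end-to-end closure is that the reverse operation is a pericyclic ring expansion. It has no entropic penalty of medium-ring cyclisation, it converts the two stereocentres of 18 (C1 and C6) into C8 and C9, and it fixes the C1=C10 geometry in the same event. The forward reaction needs a chair in which both enol-ether oxygens are axial and C2 is axial on C1.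

**Alkoxyacrylate (18 ⇒ 17 ⇒ 13 + 14).** The C9–C10 bond is cut (Claisen formylation with methyl formate 14) and the O9–MOM bond is cut (O-capture of the formyl-ester enolate). This is done on the silyl ether 13 and not on a ketone: an enone with free α′ and γ protons would be deprotonated before the ester, so the carbinol carbon is built first and masked.

**C6–C7 (13 ⇒ 12 ⇒ 7 + 9).** The Z enol ether is traced to the alkynyl ether 12, and the C6–C7 bond is cut to ketone 7 and the alkoxyacetylide made from 9. A rod-like acetylide is used in place of a vinyl metal because it attacks the enone axially, which places the new carbon cis to the C1 arm as the chair of the key step demands. The Z geometry then comes from syn semi-hydrogenation and not from a configurationally fragile vinyl anion.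

**C1–C10 (7 ⇒ 6 ⇒ 3 + 4 ⇒ 1 + 2).** The only stereocentre that is not relayed is C1. It is set by cutting the C1–C10 bond: alkylation of the RAMP azaenolate of 3-methylcyclohexenone 1 with tert-butyl bromoacetate 4, the auxiliary 2 being recovered from 6.

**Acetylide precursor (9 ⇒ 8).** The dichlorovinyl ether 9 comes in one step from 4-methoxybenzyl alcohol 8 and trichloroethylene.

## Alternatives that were turned down

**Alternative 1:** The ring would be opened at C3–C4. Forward, 9-BBN would hydroborate the terminal C2=C3 alkene of an open-chain dienoate, and zerovalent palladium generated from Pd(dppf)Cl2 with aqueous base would couple the C3 borane with a C4 alkenyl iodide to give the ten-membered Z,Z-diene lactone A1.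
- For it: the Z geometry at C4=C5 comes from the iodide, and A1 already carries the angelate, the methyl ester and a masked methylene, so its endgame is shorter and gentler than the one chosen here. On that point it is stronger.
- Against it: a ten-membered ring closed through an sp3–sp2 coupling is the least favourable ring size, and slow reductive elimination invites β-hydride loss. The borane must pick the terminal alkene of a conjugated dienoate in the presence of an angelate. The aqueous base threatens the O8 ester. All five stereocentres of the chain must be built by acyclic control before the closure.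
- In exchange, the chosen route forms the ring without high dilution and obtains C8 and C9 from one auxiliary-set centre.

**Alternative 2:** The ring would be traced to a cis-decalin through the C5–C10 bond. Forward, a C5 alkoxide would expel an antiperiplanar C1 sulfonate (Grob fragmentation), giving the 4-hydroxy-5-ketone A2 with the ring-cis enoate.
- For it: the alkene geometry follows rigidly from the antiperiplanar array, which is more certain than the chair preference relied on here, and no medium ring is closed.
- Against it: the decalin needs eight stereocentres including an angular ester. A2 still lacks the oxirane (C5 reduction, activation and closure), the lactone (side-chain oxidation and lactonisation), the methylene and the angelate, and it carries four different protecting groups, so the sequence after the fragmentation is long.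
- The chosen route is shorter overall and makes the C8–C9 diol in the ring-forming step.

**Alternative 3:** The ring would be opened at C7–C8. Forward, Zn dust or In powder would turn a C13 bromide on a butenolide into an allylmetal that adds through C7 to a tethered C8 aldehyde, closing the ring and releasing the exocyclic methylene, to give A3.
- For it: A3 has the whole skeleton, the oxirane and the methylene lactone, and needs only acylation and PMB removal. Its endgame is clearly the shortest of all, and it avoids a separate methylenation.
- Against it: it is again a ten-membered closure. It must set C7 and C8 relative to C6 and C9 inside a ring-forming transition state whose preference is hard to foresee. It exposes an α-alkoxy aldehyde and an oxirane to a Lewis-acidic metal. Its open-chain substrate, with cis oxirane, Z enoate and butenolide, must be assembled linearly.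
- The chosen route offers stereospecific transfer of chirality (the C8 and C9 configurations follow from the concerted chair shift) and an early, short access to the ring.

Key step: step 9

## Route

**Step 1**
Reactants: 1 3-methylcyclohex-2-en-1-one; 2 (R)-1-amino-2-(methoxymethyl)pyrrolidine (RAMP)
Product: 3 (E)-N-[(2R)-2-(methoxymethyl)pyrrolidin-1-yl]-3-methylcyclohex-2-en-1-imine
Conditions: 2 (1.1 equiv), p-TsOH·H2O (cat.), cyclohexane, reflux, Dean–Stark
Reagents that add atoms: none
Why: Acid-catalysed hydrazone formation; the β,β-disubstituted enone does not invite conjugate addition, and both C=N isomers lead to the same azaenolate in step 2.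

**Step 2**
Reactants: 3 RAMP hydrazone; 4 tert-butyl bromoacetate
Product: 6 tert-butyl 2-[(1R,2Z)-2-{[(2R)-2-(methoxymethyl)pyrrolidin-1-yl]imino}-4-methylcyclohex-3-en-1-yl]acetate, via lithium azaenolate 5 (not isolated)
Conditions: LiN(iPr)2, THF, −78 → 0 °C; then 4, −95 → −60 °C
Reagents that add atoms: none
Why: RAMP-hydrazone alkylation: kinetic deprotonation at the α′ methylene (the vinylogous γ positions are slower) gives the chelated azaenolate 5, and the bromoacetate enters on the face not covered by the methoxymethyl arm. By the usual azaenolate model the R auxiliary gives the R centre at C1 when the entering group outranks the ring methylene, as it does here.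

**Step 3**
Reactants: 6 alkylated hydrazone
Product: 7 tert-butyl 2-[(1R)-4-methyl-2-oxocyclohex-3-en-1-yl]acetate
Conditions: sat. aq. oxalic acid, Et2O, rt
Reagents that add atoms: water, O
Why: Two-phase oxalic acid hydrolysis of the hydrazone frees the ketone at a pH that does not enolise the α centre or touch the tert-butyl ester, and returns the auxiliary as its oxalate.

**Step 4**
Reactants: 8 4-methoxybenzyl alcohol
Product: 9 1-{[(E)-1,2-dichloroethenyl]oxymethyl}-4-methoxybenzene
Conditions: KH, THF, 0 °C; trichloroethylene, −50 °C → rt
Reagents that add atoms: trichloroethylene, ClC=C(Cl)Cl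
Why: The potassium alkoxide dehydrochlorinates trichloroethylene and adds anti to the dichloroacetylene so formed; this is the standard preparation of 1,2-dichlorovinyl ethers as alkynyl-ether precursors.

**Step 5**
Reactants: 7 keto ester; 9 dichlorovinyl ether
Product: 12 tert-butyl 2-[(1R,2R)-2-{[(4-methoxybenzyl)oxy]ethynyl}-4-methyl-2-(trimethylsilyloxy)cyclohex-3-en-1-yl]acetate, via lithium alkynyl ether 10 (not isolated), via lithium alkoxide 11 (not isolated)
Conditions: 9 (1.6 equiv), n-BuLi (3.1 equiv), THF, −78 → −40 °C; 7, −78 °C; Me3SiCl, −78 → 0 °C; aq. NaHCO3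
Reagents that add atoms: chlorotrimethylsilane, C[Si](C)(C)Cl
Why: Acetylide 1,2-addition to a ketone with silylation of the alkoxide in the flask; 10 arises from 9 by dehydrochlorination and chlorine–lithium exchange. The rod-like nucleophile attacks the half-chair enone axially, anti to the axial C1–H and therefore cis to the pseudo-equatorial CH2CO2tBu arm, which sets C6 with the oxygen trans to that arm. The silyl ether protects the acid-labile carbinol and is needed in step 7.

**Step 6**
Reactants: 12 alkynyl ether
Product: 13 tert-butyl 2-[(1R,2R)-2-[(Z)-2-{(4-methoxybenzyl)oxy}ethenyl]-4-methyl-2-(trimethylsilyloxy)cyclohex-3-en-1-yl]acetate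
Conditions: H2 (1 atm), Pd/CaCO3 poisoned with Pb(OAc)2 (Lindlar catalyst), quinoline, hexane/EtOAc, Et3N (1%), 0 °C
Reagents that add atoms: none
Why: Syn semi-hydrogenation of a 1-alkynyl ether gives the Z enol ether (the reduction step of an Arens–van Dorp sequence); the poisoned catalyst leaves the trisubstituted ring alkene and the benzylic ether alone, and working cold forestalls sigmatropic loss of the benzyl group from the ynol ether.

**Step 7**
Reactants: 13 silyl ether; 14 methyl formate
Product: 17 tert-butyl (2E)-3-(methoxymethoxy)-2-[(1R,2S)-2-[(Z)-2-{(4-methoxybenzyl)oxy}ethenyl]-4-methyl-2-(trimethylsilyloxy)cyclohex-3-en-1-yl]prop-2-enoate, via ester enolate 15 (not isolated), via formyl ester enolate 16 (not isolated)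
Conditions: LiN(iPr)2, THF, −78 °C; 14, −78 → −10 °C; DMPU, MeOCH2Cl, −10 → 0 °C
Reagents that add atoms: chloromethyl methyl ether, COCCl
Why: Claisen formylation of ester enolate 15, then O-alkylation of the formyl-ester enolate 16 by the hard chloromethyl ether. In the dipolar medium the extended enolate should give the E alkoxyacrylate (OMOM cis to C1, trans to the ester), as in β-alkoxyacrylate syntheses from substituted acetic esters. Running this after C6 is fully substituted avoids the enolisation that a free enone would suffer.

**Step 8**
Reactants: 17 silyl-protected alkoxyacrylate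
Product: 18 tert-butyl (2E)-2-[(1R,2S)-2-hydroxy-2-[(Z)-2-{(4-methoxybenzyl)oxy}ethenyl]-4-methylcyclohex-3-en-1-yl]-3-(methoxymethoxy)prop-2-enoate
Conditions: Bu4NF, AcOH (1:1), THF, 0 °C
Reagents that add atoms: none
Why: Fluoride cleaves the tertiary trimethylsilyl ether; acetic acid protonates the alkoxide at once, so the Cope shift does not start here, and the medium stays too weakly acidic to ionise the doubly allylic carbinol.

**Step 9**
Reactants: 18 cis-dialkenyl cyclohexenol
Product: 21 tert-butyl (1E,5Z,9S,10S)-10-(methoxymethoxy)-9-[(4-methoxybenzyl)oxy]-5-methyl-7-oxocyclodeca-1,5-diene-1-carboxylate, via potassium alkoxide 19 (not isolated), via potassium enolate 20 (not isolated)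
Conditions: KN(SiMe3)2 (1.05 equiv), 18-crown-6, THF, −78 → 10 °C; then AcOH/THF, −78 °C
Reagents that add atoms: none
Why: Deprotonation gives alkoxide 19, whose oxyanion weakens the doubly allylic C6–C1 bond and drives a concerted [3,3] shift that breaks C6–C1 and joins C8 to C9, leaving enolate 20, which is protonated at C7 in the cold quench. The closest known reaction type is the anionic oxy-Cope ring expansion of 1,2-dialkenylcyclohexanols to cyclodec-5-enones. The ten-membered ring arises by four-atom ring expansion of the cyclohexene (C7–C10 are inserted between C6 and C1), not by an end-to-end closure. C8 and C9 are set by the chair: both enol-ether oxygens are cis to the breaking bond and so axial, hence anti across the new bond (threo), and the absolute sense (8S,9S) is relayed suprafacially from C1 and C6. The ring-cis C1=C10 bond requires the chair with C2 axial on C1, which only the cis-dialkenyl isomer can reach. That chair should be preferred because an equatorial C2 would eclipse the C10 ester (A(1,2) strain) and because potassium can bridge O6 and O8 only there, while each of the two chairs carries one carbon–oxygen 1,3-diaxial contact. The ring alkene C4=C5 could take part only through a boat-like bicyclic array, and the tert-butyl group and the vinylogous-carbonate character of the acrylate keep the alkoxide away from C14. Enolate 20 carries O8 as a β leaving group, so it is quenched cold and not left at ambient temperature.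

**Step 10**
Reactants: 21 cyclodecadienone; 22 methyl bromoacetate
Product: 24 tert-butyl (1E,5Z,8R,9S,10S)-8-(2-methoxy-2-oxoethyl)-10-(methoxymethoxy)-9-[(4-methoxybenzyl)oxy]-5-methyl-7-oxocyclodeca-1,5-diene-1-carboxylate, via lithium enolate 23 (not isolated)
Conditions: LiN(iPr)2, THF, −78 °C; 22, −78 → −40 °C
Reagents that add atoms: none
Why: Kinetic α′ deprotonation of the enone and alkylation with an α-halo ester. In the lithium enolate with O6 cis to C8 the metal can bridge to the C8 ether oxygen; C9 and the ring then cover one face and the electrophile enters beside H8 (the sense of a Fráter–Seebach alkylation), placing C11 cis to O8 on the ring (7R). The enolate is kept at −78 °C because O8 is a β leaving group.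

**Step 11**
Reactants: 24 keto diester
Product: 26 tert-butyl (1(10)E,4Z,6S,7S,8S,9S)-9-(methoxymethoxy)-8-[(4-methoxybenzyl)oxy]-13-norgermacra-1(10),4-dien-12,6-olid-14-oate (cis-fused lactone), via hydroxy ester 25 (not isolated)
Conditions: NaBH4, CeCl3·7H2O, MeOH, −78 → −20 °C; then PPTS (cat.), CH2Cl2, rt
Reagents that add atoms: none
Why: Luche 1,2-reduction of the enone: hydride should come from the ring periphery, anti to the C7–C8 bond with the C7 arm in the inside position (Felkin–Anh), giving the 6S alcohol with O6 cis to the acetate arm. This cis γ-hydroxy methyl ester closes to the γ-lactone by acyl substitution (5-exo-trig), while the tert-butyl ester does not react.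

**Step 12**
Reactants: 26 cis-lactone
Product: 30 tert-butyl (1(10)E,4Z,6S,7S,8S,9S)-9-(methoxymethoxy)-8-[(4-methoxybenzyl)oxy]germacra-1(10),4,11(13)-trien-12,6-olid-14-oate, via lactone enolate 27 (not isolated), via Mannich base 28 (not isolated), via ammonium iodide 29 (not isolated)
Conditions: LiN(iPr)2 (1.1 equiv), THF, −78 °C; CH2=NMe2+ I− (Eschenmoser's salt), −78 → 0 °C; MeI, MeOH, rt; aq. NaHCO3, EtOAc, rt
Reagents that add atoms: N,N-dimethylmethyleneiminium iodide, C=[N+](C)C.[I-]
Why: α-Methylenation of a γ-lactone by Mannich reaction of its enolate, exhaustive methylation and β-elimination of trimethylamine. The lactone α-methylene is the most acidic kinetic site, and the C11 centre of 28 and 29 (drawn for attack on the convex face) disappears in the elimination.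

**Step 13**
Reactants: 30 methylene lactone
Product: 31 tert-butyl (1(10)E,4Z,6S,7R,8S,9S)-8-hydroxy-9-(methoxymethoxy)germacra-1(10),4,11(13)-trien-12,6-olid-14-oate
Conditions: DDQ, CH2Cl2/pH 7 buffer (10:1), 0 °C
Reagents that add atoms: none
Why: Oxidative cleavage of the 4-methoxybenzyl ether by hydride abstraction and hydrolysis; O9 is capped as MOM so no acetal can form, and the buffered medium spares the alkenes and the MOM group.

**Step 14**
Reactants: 31 C8 alcohol; 32 angelic acid [(Z)-2-methylbut-2-enoic acid]
Product: 34 tert-butyl (1(10)E,4Z,6S,7S,8S,9S)-9-(methoxymethoxy)-8-{[(Z)-2-methylbut-2-enoyl]oxy}germacra-1(10),4,11(13)-trien-12,6-olid-14-oate, via mixed anhydride 33 (not isolated)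
Conditions: 32, 2,4,6-trichlorobenzoyl chloride, Et3N, toluene, rt; then 31, toluene, 75 °C
Reagents that add atoms: none
Why: Esterification through the 2,4,6-trichlorobenzoyl mixed anhydride (Yamaguchi type), run without a nucleophilic catalyst because reversible addition of such a catalyst to the angeloyl unit turns it into the tiglate. The hindered aroyl carbonyl directs the alcohol to the angeloyl carbonyl.

**Step 15**
Reactants: 34 angelate
Product: 35 (1(10)E,4Z,6S,7S,8S,9S)-9-hydroxy-8-{[(Z)-2-methylbut-2-enoyl]oxy}germacra-1(10),4,11(13)-trien-12,6-olid-14-oic acid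
Conditions: TFA/CH2Cl2 (1:4), H2O (2 equiv), anisole, 0 °C → rt
Reagents that add atoms: none
Why: Acidolysis removes the tert-butyl ester (as isobutene) and the MOM acetal in one operation. Lactone, angelate and enoate tolerate the acid, and the step is placed before the oxirane exists.

**Step 16**
Reactants: 35 hydroxy acid
Product: 36 methyl (1(10)E,4Z,6S,7S,8S,9S)-9-hydroxy-8-{[(Z)-2-methylbut-2-enoyl]oxy}germacra-1(10),4,11(13)-trien-12,6-olid-14-oate
Conditions: MeI, KHCO3, DMF, 0 °C → rt
Reagents that add atoms: iodomethane, CI
Why: O-Alkylation of the carboxylate, chosen over diazomethane because the α-methylene lactone is a dipolarophile. Bicarbonate is too weak to move the angelate to O9 or to alkylate the hydroxyl.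

**Step 17**
Reactants: 36 diene lactone
Product: 37 methyl (1(10)E,4R,5S,6R,7R,8S,9S)-4,5-epoxy-9-hydroxy-8-{[(Z)-2-methylbut-2-enoyl]oxy}germacra-1(10),11(13)-dien-12,6-olid-14-oate (CNP0251641.1)
Conditions: mCPBA, NaHCO3, CH2Cl2, −20 → 0 °C
Reagents that add atoms: 3-chloroperbenzoic acid, O=C(OO)c1cccc(Cl)c1
Why: Prilezhaev epoxidation: C4=C5 is the only alkene not conjugated to a carbonyl, and concerted syn transfer keeps C3 and C6 cis. With H6 eclipsing the alkene to avoid A(1,3) strain with C3, the ring carbons C7 and C2 cover one face, so the peracid should add from the periphery on the O6 side, which corresponds to 4R,5S.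

## Compound list

1 | 3-methylcyclohex-2-en-1-one | CC1=CC(=O)CCC1 | starting material
2 | (R)-1-amino-2-(methoxymethyl)pyrrolidine (RAMP) | COC[C@H]1CCCN1N | starting material
3 | (E)-N-[(2R)-2-(methoxymethyl)pyrrolidin-1-yl]-3-methylcyclohex-2-en-1-imine | COC[C@H]1CCCN1/N=C1\CCCC(C)=C1 | intermediate
4 | tert-butyl bromoacetate | CC(C)(C)OC(=O)CBr | starting material
5 | lithium azaenolate of 3 (not isolated) | COC[C@H]1CCCN1N([Li])C1=CCCC(C)=C1 | intermediate
6 | tert-butyl 2-[(1R,2Z)-2-{[(2R)-2-(methoxymethyl)pyrrolidin-1-yl]imino}-4-methylcyclohex-3-en-1-yl]acetate | COC[C@H]1CCCN1/N=C1\C=C(C)CC[C@@H]1CC(=O)OC(C)(C)C | intermediate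
7 | tert-butyl 2-[(1R)-4-methyl-2-oxocyclohex-3-en-1-yl]acetate | CC1=CC(=O)[C@@H](CC(=O)OC(C)(C)C)CC1 | intermediate
8 | 4-methoxybenzyl alcohol | COc1ccc(CO)cc1 | starting material
9 | 1-{[(E)-1,2-dichloroethenyl]oxymethyl}-4-methoxybenzene | COc1ccc(CO/C(Cl)=C\Cl)cc1 | intermediate
10 | lithium [(4-methoxybenzyl)oxy]acetylide (not isolated) | [Li]C#COCc1ccc(OC)cc1 | intermediate
11 | lithium alkoxide of the acetylide adduct of 7, (1R,2R) (not isolated) | CC1=C[C@@](O[Li])(C#COCc2ccc(OC)cc2)[C@@H](CC(=O)OC(C)(C)C)CC1 | intermediate
12 | tert-butyl 2-[(1R,2R)-2-{[(4-methoxybenzyl)oxy]ethynyl}-4-methyl-2-(trimethylsilyloxy)cyclohex-3-en-1-yl]acetate | CC1=C[C@@](O[Si](C)(C)C)(C#COCc2ccc(OC)cc2)[C@@H](CC(=O)OC(C)(C)C)CC1 | intermediate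
13 | tert-butyl 2-[(1R,2R)-2-[(Z)-2-{(4-methoxybenzyl)oxy}ethenyl]-4-methyl-2-(trimethylsilyloxy)cyclohex-3-en-1-yl]acetate | CC1=C[C@@](O[Si](C)(C)C)(/C=C\OCc2ccc(OC)cc2)[C@@H](CC(=O)OC(C)(C)C)CC1 | intermediate
14 | methyl formate | COC=O | starting material
15 | lithium ester enolate of 13 (not isolated) | CC1=C[C@@](O[Si](C)(C)C)(/C=C\OCc2ccc(OC)cc2)[C@@H](/C=C(/O[Li])OC(C)(C)C)CC1 | intermediate
16 | lithium enolate of the α-formyl ester, chelated form (not isolated) | CC1=C[C@@](O[Si](C)(C)C)(/C=C\OCc2ccc(OC)cc2)[C@@H](/C(C(=O)OC(C)(C)C)=C/O[Li])CC1 | intermediate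
17 | tert-butyl (2E)-3-(methoxymethoxy)-2-[(1R,2S)-2-[(Z)-2-{(4-methoxybenzyl)oxy}ethenyl]-4-methyl-2-(trimethylsilyloxy)cyclohex-3-en-1-yl]prop-2-enoate | CC1=C[C@@](O[Si](C)(C)C)(/C=C\OCc2ccc(OC)cc2)[C@@H](/C(C(=O)OC(C)(C)C)=C\OCOC)CC1 | intermediate
18 | tert-butyl (2E)-2-[(1R,2S)-2-hydroxy-2-[(Z)-2-{(4-methoxybenzyl)oxy}ethenyl]-4-methylcyclohex-3-en-1-yl]-3-(methoxymethoxy)prop-2-enoate | CC1=C[C@@](O)(/C=C\OCc2ccc(OC)cc2)[C@@H](/C(C(=O)OC(C)(C)C)=C\OCOC)CC1 | intermediate
19 | potassium alkoxide of 18 (not isolated) | CC1=C[C@@](O[K])(/C=C\OCc2ccc(OC)cc2)[C@@H](/C(C(=O)OC(C)(C)C)=C\OCOC)CC1 | intermediate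
20 | potassium C6=C7 enolate of 21, O6 cis to C8, (8S,9S) (not isolated) | C/C1=C/C(O[K])=C/[C@H](OCc2ccc(OC)cc2)[C@@H](OCOC)/C(C(=O)OC(C)(C)C)=C\CC1 | intermediate
21 | tert-butyl (1E,5Z,9S,10S)-10-(methoxymethoxy)-9-[(4-methoxybenzyl)oxy]-5-methyl-7-oxocyclodeca-1,5-diene-1-carboxylate | C/C1=C/C(=O)C[C@H](OCc2ccc(OC)cc2)[C@@H](OCOC)/C(C(=O)OC(C)(C)C)=C\CC1 | intermediate
22 | methyl bromoacetate | COC(=O)CBr | starting material
23 | lithium C6=C7 enolate of 21 (not isolated) | C/C1=C/C(O[Li])=C/[C@H](OCc2ccc(OC)cc2)[C@@H](OCOC)/C(C(=O)OC(C)(C)C)=C\CC1 | intermediate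
24 | tert-butyl (1E,5Z,8R,9S,10S)-8-(2-methoxy-2-oxoethyl)-10-(methoxymethoxy)-9-[(4-methoxybenzyl)oxy]-5-methyl-7-oxocyclodeca-1,5-diene-1-carboxylate | C/C1=C/C(=O)[C@H](CC(=O)OC)[C@H](OCc2ccc(OC)cc2)[C@@H](OCOC)/C(C(=O)OC(C)(C)C)=C\CC1 | intermediate
25 | tert-butyl (1E,5Z,7S,8S,9S,10S)-7-hydroxy-8-(2-methoxy-2-oxoethyl)-10-(methoxymethoxy)-9-[(4-methoxybenzyl)oxy]-5-methylcyclodeca-1,5-diene-1-carboxylate (not isolated) | C/C1=C/[C@H](O)[C@H](CC(=O)OC)[C@H](OCc2ccc(OC)cc2)[C@@H](OCOC)/C(C(=O)OC(C)(C)C)=C\CC1 | intermediate
26 | tert-butyl (1(10)E,4Z,6S,7S,8S,9S)-9-(methoxymethoxy)-8-[(4-methoxybenzyl)oxy]-13-norgermacra-1(10),4-dien-12,6-olid-14-oate | C/C1=C/[C@@H]2OC(=O)C[C@@H]2[C@H](OCc3ccc(OC)cc3)[C@@H](OCOC)/C(C(=O)OC(C)(C)C)=C\CC1 | intermediate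
27 | lithium enolate of lactone 26 (not isolated) | C/C1=C/[C@@H]2OC(O[Li])=C[C@@H]2[C@H](OCc3ccc(OC)cc3)[C@@H](OCOC)/C(C(=O)OC(C)(C)C)=C\CC1 | intermediate
28 | (11R)-11-[(dimethylamino)methyl] derivative of 26 (not isolated) | C/C1=C/[C@@H]2OC(=O)[C@@H](CN(C)C)[C@@H]2[C@H](OCc3ccc(OC)cc3)[C@@H](OCOC)/C(C(=O)OC(C)(C)C)=C\CC1 | intermediate
29 | (11R)-11-[(trimethylammonio)methyl] derivative of 26, iodide (not isolated) | C/C1=C/[C@@H]2OC(=O)[C@@H](C[N+](C)(C)C)[C@@H]2[C@H](OCc3ccc(OC)cc3)[C@@H](OCOC)/C(C(=O)OC(C)(C)C)=C\CC1.[I-] | intermediate
30 | tert-butyl (1(10)E,4Z,6S,7S,8S,9S)-9-(methoxymethoxy)-8-[(4-methoxybenzyl)oxy]germacra-1(10),4,11(13)-trien-12,6-olid-14-oate | C/C1=C/[C@@H]2OC(=O)C(=C)[C@@H]2[C@H](OCc3ccc(OC)cc3)[C@@H](OCOC)/C(C(=O)OC(C)(C)C)=C\CC1 | intermediate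
31 | tert-butyl (1(10)E,4Z,6S,7R,8S,9S)-8-hydroxy-9-(methoxymethoxy)germacra-1(10),4,11(13)-trien-12,6-olid-14-oate | C/C1=C/[C@@H]2OC(=O)C(=C)[C@@H]2[C@H](O)[C@@H](OCOC)/C(C(=O)OC(C)(C)C)=C\CC1 | intermediate
32 | angelic acid, (Z)-2-methylbut-2-enoic acid | C/C=C(/C)C(=O)O | starting material
33 | angelic 2,4,6-trichlorobenzoic anhydride (not isolated) | C/C=C(/C)C(=O)OC(=O)c1c(Cl)cc(Cl)cc1Cl | intermediate
34 | tert-butyl (1(10)E,4Z,6S,7S,8S,9S)-9-(methoxymethoxy)-8-{[(Z)-2-methylbut-2-enoyl]oxy}germacra-1(10),4,11(13)-trien-12,6-olid-14-oate | C/C1=C/[C@@H]2OC(=O)C(=C)[C@@H]2[C@H](OC(=O)/C(C)=C\C)[C@@H](OCOC)/C(C(=O)OC(C)(C)C)=C\CC1 | intermediate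
35 | (1(10)E,4Z,6S,7S,8S,9S)-9-hydroxy-8-{[(Z)-2-methylbut-2-enoyl]oxy}germacra-1(10),4,11(13)-trien-12,6-olid-14-oic acid | C/C1=C/[C@@H]2OC(=O)C(=C)[C@@H]2[C@H](OC(=O)/C(C)=C\C)[C@@H](O)/C(C(=O)O)=C\CC1 | intermediate
36 | methyl (1(10)E,4Z,6S,7S,8S,9S)-9-hydroxy-8-{[(Z)-2-methylbut-2-enoyl]oxy}germacra-1(10),4,11(13)-trien-12,6-olid-14-oate | C/C1=C/[C@@H]2OC(=O)C(=C)[C@@H]2[C@H](OC(=O)/C(C)=C\C)[C@@H](O)/C(C(=O)OC)=C\CC1 | intermediate
37 | methyl (1(10)E,4R,5S,6R,7R,8S,9S)-4,5-epoxy-9-hydroxy-8-{[(Z)-2-methylbut-2-enoyl]oxy}germacra-1(10),11(13)-dien-12,6-olid-14-oate (CNP0251641.1) | C=C1C(=O)O[C@@H]2[C@H]1[C@H](OC(=O)/C(C)=C\C)[C@@H](O)/C(C(=O)OC)=C\CC[C@@]1(C)O[C@@H]21 | target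

## Step count and least certain steps

Total step count: 17. Longest linear sequence: 16 (steps 1–3 and 5–17, from 1); step 4 is a one-step side branch from 8.

**Step 9 (key step).** Two processes may spoil it. The first is a poor choice between the two chairs open to the cis-dialkenyl alkoxide: the chair with C2 equatorial would give the ring-trans enoate with both new centres inverted, and only the eclipsing of C2 with the C10 ester and potassium bridging argue against it. The second is β-elimination of the C8 oxygen from the enolate once it has formed, or attack of the alkoxide on C14 if the shift is slow.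
Fallback: set out from 17 and run the rearrangement without any anion. Heating the trimethylsilyl ether in base-washed glass (toluene, sealed, about 140–160 °C, a trace of Et3N) is a thermal silyloxy-Cope shift and should give the trimethylsilyl enol ether of 21, F1, which cannot eliminate. Cold Bu4NF/AcOH then releases the ketone, and the route is rejoined at 21.

**Step 5.** The ynol ether in 11 and 12 may hydrate or shed its benzyl group by sigmatropic shift before it is reduced, and axial attack of the acetylide may be incomplete.

**Step 10.** Deprotonation of 21 does not fix the enolate geometry, so the face selectivity at C7 may be poor, and the enolate may expel the C8 oxygen.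
Fallback: set out from 18 and use the enolate that the rearrangement itself delivers. The Cope shift gives 20 with O6 cis to C8 by necessity. Adding LiBr at −78 °C (to give 23 with a defined geometry) and then 22 to the same flask should give 24 directly. No compound outside the compound list is formed (F0).

**Step 11.** Hydride may attack the other face of the C6 carbonyl if the ring does not adopt the assumed local conformation, giving the C6 epimer, which cannot form the cis lactone.
Fallback: set out from 24 and correct C6 by inversion. The 6-epi hydroxy ester F2 is saponified at the methyl ester (LiOH, THF/H2O; the tert-butyl ester stays) to the hydroxy acid F3. Mitsunobu lactonisation (PPh3, DIAD) closes the lactone with inversion at C6; five-membered closure at C6 should beat allylic transposition to C4. The route is rejoined at 26.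

**Step 14.** The hindered C8 hydroxyl may acylate slowly, and the angeloyl unit may isomerise to the tiglate under prolonged heating with amine.
Fallback: build the Z alkene after the ester bond. Set out from 31 and esterify with 2-[bis(2,2,2-trifluoroethoxy)phosphoryl]propanoic acid (carbodiimide, DMAP) to the phosphonate ester F4. A Still–Gennari olefination (KN(SiMe3)2, 18-crown-6, acetaldehyde, −78 °C) then forms the Z trisubstituted enoate, and the route is rejoined at 34.

**Step 17.** The peracid may choose the other face of C4=C5 if the allylic C6–O bond, and not the ring, controls the approach.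
Fallback: set out from 36 and deliver the oxygen anti to the first electrophile. N-Bromosuccinimide in aqueous THF attacks the face the peracid would take and water opens the bromonium ion at C4, giving the bromohydrin F5 (4-hydroxy, 5-bromo). DBU in CH2Cl2 closes the oxirane by displacement at C5 with inversion, so the oxygen ends on the opposite face, and the route is rejoined at 37.

## Further compounds

F1 | step 9 | trimethylsilyl enol ether of 21 (C6=C7, O6 cis to C8; 8S,9S) | C/C1=C/C(O[Si](C)(C)C)=C/[C@H](OCc2ccc(OC)cc2)[C@@H](OCOC)/C(C(=O)OC(C)(C)C)=C\CC1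
F0 | step 10 | none | none
F2 | step 11 | tert-butyl (1E,5Z,7R,8S,9S,10S)-7-hydroxy-8-(2-methoxy-2-oxoethyl)-10-(methoxymethoxy)-9-[(4-methoxybenzyl)oxy]-5-methylcyclodeca-1,5-diene-1-carboxylate (C6 epimer of 25) | C/C1=C/[C@@H](O)[C@H](CC(=O)OC)[C@H](OCc2ccc(OC)cc2)[C@@H](OCOC)/C(C(=O)OC(C)(C)C)=C\CC1
F3 | step 11 | 2-[(1S,2E,6Z,8R,9S,10S)-2-(tert-butoxycarbonyl)-8-hydroxy-10-(methoxymethoxy)-9-[(4-methoxybenzyl)oxy]-6-methylcyclodeca-2,6-dien-1-yl... acid form of F2: carboxylic acid from saponification of the methyl ester of F2 | C/C1=C/[C@@H](O)[C@H](CC(=O)O)[C@H](OCc2ccc(OC)cc2)[C@@H](OCOC)/C(C(=O)OC(C)(C)C)=C\CC1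
F4 | step 14 | 8-O-{2-[bis(2,2,2-trifluoroethoxy)phosphoryl]propanoyl} derivative of 31 (either epimer at the phosphonate-bearing carbon) | C/C1=C/[C@@H]2OC(=O)C(=C)[C@@H]2[C@H](OC(=O)C(C)P(=O)(OCC(F)(F)F)OCC(F)(F)F)[C@@H](OCOC)/C(C(=O)OC(C)(C)C)=C\CC1
F5 | step 17 | bromohydrin of 36: 5-bromo-4-hydroxy compound, bromine anti to the C4 hydroxyl, C4 oxygen on the face of the target oxirane | C=C1C(=O)O[C@@H]2[C@H]1[C@H](OC(=O)/C(C)=C\C)[C@@H](O)/C(C(=O)OC)=C\CC[C@@](C)(O)[C@@H]2Br
A1 | alternative 1 | ten-membered Z,Z-diene lactone with angelate, O9 triethylsilyl ether and C13 silyloxymethyl group | C/C1=C/[C@@H]2OC(=O)[C@@H](CO[Si](C)(C)C(C)(C)C)[C@@H]2[C@H](OC(=O)/C(C)=C\C)[C@@H](O[Si](CC)(CC)CC)/C(C(=O)OC)=C\CC1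
A2 | alternative 2 | ten-membered 4-hydroxy-5-ketone with ring-cis enoate | C[C@]1(O)C(=O)[C@H](OCc2ccc(OC)cc2)[C@H](CCO[Si](C)(C)C(C)(C)C)[C@H](O[Si](CC)(CC)CC)[C@@H](O[Si](C)(C)C(C)(C)C)/C(C(=O)OC)=C\CC1
A3 | alternative 3 | full skeleton with free O8 hydroxyl and 4-methoxybenzyl ether on O9 | C=C1C(=O)O[C@@H]2[C@H]1[C@H](O)[C@@H](OCc3ccc(OC)cc3)/C(C(=O)OC)=C\CC[C@@]1(C)O[C@@H]21
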